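**Retrosynthetic overview**
1. 28 ⇐ 27 (hydrogenolysis) ⇐ 26 (fluoride opens a temporary O4–SiMe2–C15 ring, giving the C15 methyl and the C4 hydroxyl) ⇐ 25 (OsO4 on C8=C9) ⇐ ketone 22 (via its enol triflate).
2. Key disconnection 22 ⇒ 19: C1–C5 and C6–C7 are made together by an iron-hydride radical cascade, 5-exo onto an (E)-enol 4-(benzyloxy)benzoate, then 7-endo onto an isopropenyl ketone.
3. Enabling feature: C5–C6 (ring-fusion CH and ester-bearing CH) is a two-carbon unit between the quaternary C1 and C7, which are 1,5-related through C10–C9–C8. With C6 oxygenated and C9 at the ketone level, C5=C6 can be an enol ester that relays a C1 radical to C7. O4 and C15 are cis on the five-membered ring, so an O4–Si–C15 tether fixes C1 from C4.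
4. Ring order: temporary seven-membered oxasilepine (ring-closing metathesis) → cyclopentane → cycloheptane (both in step 11) → tether ring removed (step 15). 19 ⇐ 17 ⇐ alkyne 14 + acid 16; 14 ⇐ silyl ether 7 + vinyl bromide 10; 7 ⇐ (R)-alcohol 5, the only stereocentre set by a catalyst.

Key step: step 11

Numbering used in the text (daucane numbering): C1 quaternary ring-fusion carbon, C15 its methyl, C2 and C3 the cyclopentane methylenes, C4 the isopropyl carbinol carbon (oxygen O4), C5 the ring-fusion CH, C6 the ester-bearing CH, C7 CH2, C8 the methyl carbinol carbon, C9 CH(OH), C10 CH2; β is the face that carries C15, α the opposite face.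
Assumption: allyldiisopropoxyborane (4) is treated as an available reagent; the carbinol centre that becomes C9 (compounds 10 to 18) and C8 in 22 are carried as epimer mixtures because both are erased later (steps 10 and 12).

**Step 1**
Reactants: 1 2-methylpropanoyl chloride; 2 bis(trimethylsilyl)acetylene
Product: 3 4-methyl-1-(trimethylsilyl)pent-1-yn-3-one
Conditions: AlCl3, CH2Cl2, 0 °C
Reagents that add atoms: none
Why: Friedel–Crafts-type acylation of the bis-silyl alkyne by ipso substitution of one silyl group should stop at the mono-acylated silyl ynone because the product alkyne is deactivated.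

**Step 2**
Reactants: 3 silyl ynone; 4 allyldiisopropoxyborane
Product: 5 (3R)-3-(propan-2-yl)-1-(trimethylsilyl)hex-5-en-1-yn-3-ol
Conditions: 3,3′-Br2-BINOL (15 mol %; the enantiomer of the diol is chosen to give the 3R alcohol), PhCF3/toluene, −35 °C; aqueous work-up
Reagents that add atoms: none
Why: Chiral-diol-catalysed asymmetric allylboration of a ketone through a closed six-membered transition state should differentiate the branched isopropyl group from the linear alkynyl group and so set C4, the one stereocentre from which all others are relayed.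

**Step 3**
Reactants: 5 tertiary propargylic alcohol; 6 (bromomethyl)chlorodimethylsilane
Product: 7 (bromomethyl)dimethylsilyl ether of 5
Conditions: Et3N, DMAP (cat.), CH2Cl2, 0 → 23 °C
Reagents that add atoms: none
Why: Silyl ether formation from a chlorosilane and a tertiary alcohol ties the carbon that becomes C15 to O4 through silicon.

**Step 4**
Reactants: 8 2,3-dibromoprop-1-ene; 9 methacrolein
Product: 10 5-bromo-2-methylhexa-1,5-dien-3-ol (racemic)
Conditions: Zn dust, THF/sat. aq. NH4Cl, 0 → 23 °C
Reagents that add atoms: none
Why: Barbier allylation, in which the allylzinc formed from the allylic bromide adds 1,2 to the enal while the vinylic bromide stays intact; the new carbinol centre is oxidised later, so the racemate is used.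

**Step 5**
Reactants: 7 bromomethylsilyl ether; 10 bromodienol
Product: 13 allylsilane dienol, via silylmethyl Grignard reagent 11 (not isolated), via chloromagnesium alkoxide of the bromodienol 12 (not isolated)
Conditions: 7, Mg, THF, 40 °C; 10, iPrMgCl (1.0 equiv), THF, 0 °C; then both combined, Pd(PPh3)4 (5 mol %), THF, 50 °C
Reagents that add atoms: none
Why: Kumada coupling of an α-silyl Grignard reagent with a 2-bromoalkene under zerovalent palladium catalysis is the standard route to 2-substituted allylsilanes, and the hydroxyl group is masked as its magnesium alkoxide.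

**Step 6**
Reactants: 13 allylsilane dienol
Product: 14 terminal alkyne
Conditions: AgNO3 (20 mol %), acetone/H2O, 23 °C
Reagents that add atoms: none
Why: Silver-catalysed protodesilylation is selective for the C(sp)–Si bond and should leave the hindered silyl ether and the allylsilane untouched.

**Step 7**
Reactants: 14 terminal alkyne
Product: 15 (E)-alkenyl pinacol boronate
Conditions: pinacolborane (2.5 equiv), Cp2Zr(H)Cl (10 mol %), Et3N (10 mol %), CH2Cl2, 23 °C; MeOH quench
Reagents that add atoms: pinacolborane, B1OC(C)(C)C(C)(C)O1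
Why: Zirconium-catalysed syn hydroboration of a terminal alkyne gives the E alkenylboronate, and alkynes react much faster than the alkenes present.

**Step 8**
Reactants: 15 (E)-alkenyl pinacol boronate; 16 4-(benzyloxy)benzoic acid
Product: 17 (E)-enol 4-(benzyloxy)benzoate
Conditions: Cu(OAc)2 (20 mol %), DMAP, 4 Å molecular sieves, O2 (1 atm), MeCN, 40 °C
Reagents that add atoms: none
Why: Chan–Lam-type oxidative copper coupling of an alkenylboron compound with a carboxylic acid should form the enol ester with retention of the E geometry and brings in the aroyl group of the target before the rings are built.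

**Step 9**
Reactants: 17 (E)-enol ester triene
Product: 18 seven-membered oxasilepine
Conditions: second-generation Grubbs catalyst (5 mol %), CH2Cl2 (0.005 M), 40 °C
Reagents that add atoms: none
Why: Silicon-tethered ring-closing metathesis between the allyl group and the 1,1-disubstituted allylsilane alkene closes the temporary ring and creates the trisubstituted C1=C2 alkene, the isopropenyl carbinol and enol ester alkenes being poor metathesis partners.

**Step 10**
Reactants: 18 oxasilepine allylic alcohol
Product: 19 oxasilepine isopropenyl ketone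
Conditions: Dess–Martin periodinane, NaHCO3, CH2Cl2, 0 °C; used without storage
Reagents that add atoms: none
Why: Dess–Martin oxidation of the allylic alcohol unveils the enone acceptor under buffered, non-basic conditions that should not move the β,γ-alkene into conjugation.

**Step 11**
Reactants: 19 oxasilepine isopropenyl ketone
Product: 22 silicon-bridged tricyclic C9 ketone, via tertiary C1 radical 20 (not isolated), via bridged C6 radical 21 (not isolated)
Conditions: Fe(acac)3 (30 mol %), PhSiH3 (2.5 equiv, slow addition), EtOH/(CH2OH)2 5:1 (0.01 M), 60 °C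
Reagents that add atoms: none
Why: Proposed new method: hydrogen atom transfer from an iron hydride to C2 of the trisubstituted ring alkene gives the tertiary C1 radical, which adds 5-exo-trig to C5 of the enol ester across the oxasilepine (a bridged, boat-like closure that forms the cyclopentane inside an oxasilabicyclo[3.2.1]octane); the nucleophilic α-acyloxy C6 radical then adds 7-endo-trig to the unsubstituted terminus C7 of the isopropenyl ketone, and the α-keto C8 radical is reduced by divalent iron and protonated by ethanol. The closest known reaction types are the Fe(acac)3/PhSiH3 reductive alkene–enone coupling, including its radical bicyclisations, and silicon-tethered radical cyclisations that deliver a methyl group cis to a hydroxyl. C1 is controlled by the O4–SiMe2–C15 tether, which can bridge the new five-membered ring on one face only, so C15 ends up cis to O4 and C10 trans; at C5, C6 should take the position over the ring oxygen, which carries no hydrogen, instead of the position over the C2–C3 bridge; at C6 the radical should close through the rotamer with its hydrogen between the quaternary C1 and C4 and the aroyloxy group outward, pseudo-equatorial in a chair-like seven-ring transition state. The step needs hydrogen atom transfer to the electron-rich trisubstituted allylsilane alkene and not to the enone or the 1,2-disubstituted enol ester (the donor/acceptor preference of this catalyst system), and 7-endo closure ahead of 6-exo closure and of reduction of the C6 radical (attack at the free CH2 terminus of an α-substituted enone, no 1,5-hydrogen within reach of C6, low silane concentration).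

**Step 12**
Reactants: 22 tricyclic C9 ketone
Product: 24 C8=C9 enol triflate, via potassium C8=C9 enolate 23 (not isolated)
Conditions: KN(SiMe3)2 (0.95 equiv), THF, −78 → 0 °C (equilibration); PhNTf2, −78 → 23 °C
Reagents that add atoms: N-phenylbis(trifluoromethanesulfonimide), O=S(=O)(N(c1ccccc1)S(=O)(=O)C(F)(F)F)C(F)(F)F
Why: Enolate equilibration to the more substituted C8=C9 isomer (C10 is neopentyl, next to the quaternary C1) followed by O-sulfonylation should give the tetrasubstituted enol triflate and erases the uncontrolled C8 centre.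

**Step 13**
Reactants: 24 enol triflate
Product: 25 C8=C9 alkene
Conditions: Pd(OAc)2 (5 mol %), PPh3 (10 mol %), HCO2H, Bu3N, DMF, 60 °C
Reagents that add atoms: none
Why: Palladium-catalysed formate reduction of an enol triflate (hydride transfer from formate to the vinylpalladium species) should give the trisubstituted alkene without touching the ester or the benzyl ether.

**Step 14**
Reactants: 25 C8=C9 alkene
Product: 26 silicon-bridged 8α,9α-diol
Conditions: OsO4 (5 mol %), N-methylmorpholine N-oxide, acetone/H2O, 23 °C
Reagents that add atoms: OsO4 (catalytic oxygen carrier), O=[Os](=O)(=O)=O; N-methylmorpholine N-oxide, C[N+]1([O-])CCOCC1; water, O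
Why: Catalytic syn dihydroxylation should take place on the α face of the cycloheptene, opposite to C15 and its silicon bridge, which sets C8 and C9 together and cis.

**Step 15**
Reactants: 26 silicon-bridged diol
Product: 27 4′-O-benzyl ether of the target
Conditions: Bu4NF (5 equiv), DMF, 70 °C
Reagents that add atoms: none
Why: Fluoride-induced protodesilylation of the cyclic alkoxysilane (removal of a temporary silicon tether) should protonate the C15–Si bond to give the angular methyl group and free the C4 hydroxyl without change at any stereocentre.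

**Step 16**
Reactants: 27 benzyl-protected target
Product: 28 target
Conditions: H2 (1 atm), Pd/C, EtOAc, 23 °C
Reagents that add atoms: none
Why: Hydrogenolysis of the benzyl aryl ether frees the phenol; no alkene remains and the benzoate ester is inert.

**Compound list**
1 | 2-methylpropanoyl chloride | CC(C)C(Cl)=O | starting material
2 | bis(trimethylsilyl)acetylene | C[Si](C)(C)C#C[Si](C)(C)C | starting material
3 | 4-methyl-1-(trimethylsilyl)pent-1-yn-3-one | CC(C)C(=O)C#C[Si](C)(C)C | intermediate
4 | allyldiisopropoxyborane | C=CCB(OC(C)C)OC(C)C | starting material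
5 | (3R)-3-(propan-2-yl)-1-(trimethylsilyl)hex-5-en-1-yn-3-ol | CC(C)[C@](C#C[Si](C)(C)C)(O)CC=C | intermediate
6 | (bromomethyl)chlorodimethylsilane | C[Si](C)(Cl)CBr | starting material
7 | (3R)-3-{[(bromomethyl)dimethylsilyl]oxy}-3-(propan-2-yl)-1-(trimethylsilyl)hex-5-en-1-yne | CC(C)[C@](C#C[Si](C)(C)C)(O[Si](C)(C)CBr)CC=C | intermediate
8 | 2,3-dibromoprop-1-ene | C=C(Br)CBr | starting material
9 | methacrolein (2-methylprop-2-enal) | CC(=C)C=O | starting material
10 | 5-bromo-2-methylhexa-1,5-dien-3-ol (racemic) | C=C(Br)CC(O)C(C)=C | intermediate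
11 | Grignard reagent of 7: bromo[(dimethyl{[(3R)-3-(propan-2-yl)-1-(trimethylsilyl)hex-5-en-1-yn-3-yl]oxy}silyl)methyl]magnesium | CC(C)[C@](C#C[Si](C)(C)C)(O[Si](C)(C)C[Mg]Br)CC=C | intermediate
12 | chloromagnesium 5-bromo-2-methylhexa-1,5-dien-3-olate | C=C(Br)CC(O[Mg]Cl)C(C)=C | intermediate
13 | 5-[(dimethyl{[(3R)-3-(propan-2-yl)-1-(trimethylsilyl)hex-5-en-1-yn-3-yl]oxy}silyl)methyl]-2-methylhexa-1,5-dien-3-ol (carbinol centre as epimer mixture) | CC(C)[C@](C#C[Si](C)(C)C)(O[Si](C)(C)CC(=C)CC(O)C(C)=C)CC=C | intermediate
14 | 5-[(dimethyl{[(3R)-3-(propan-2-yl)hex-5-en-1-yn-3-yl]oxy}silyl)methyl]-2-methylhexa-1,5-dien-3-ol | CC(C)[C@](C#C)(O[Si](C)(C)CC(=C)CC(O)C(C)=C)CC=C | intermediate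
15 | 5-[(dimethyl{[(1E,3R)-3-(propan-2-yl)-1-(4,4,5,5-tetramethyl-1,3,2-dioxaborolan-2-yl)hexa-1,5-dien-3-yl]oxy}silyl)methyl]-2-methylhexa-1,5-dien-3-ol | CC(C)[C@](/C=C/B1OC(C)(C)C(C)(C)O1)(O[Si](C)(C)CC(=C)CC(O)C(C)=C)CC=C | intermediate
16 | 4-(benzyloxy)benzoic acid | OC(=O)c1ccc(OCc2ccccc2)cc1 | starting material
17 | (1E,3R)-3-{[(4-hydroxy-5-methyl-2-methylidenehex-5-en-1-yl)dimethylsilyl]oxy}-3-(propan-2-yl)hexa-1,5-dien-1-yl 4-(benzyloxy)benzoate | CC(C)[C@](/C=C/OC(=O)c1ccc(OCc2ccccc2)cc1)(O[Si](C)(C)CC(=C)CC(O)C(C)=C)CC=C | intermediate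
18 | (E)-2-[(7R)-4-(2-hydroxy-3-methylbut-3-en-1-yl)-2,2-dimethyl-7-(propan-2-yl)-2,3,6,7-tetrahydro-1,2-oxasilepin-7-yl]ethenyl 4-(benzyloxy)benzoate | CC(C)[C@]1(/C=C/OC(=O)c2ccc(OCc3ccccc3)cc2)O[Si](C)(C)CC(CC(O)C(C)=C)=CC1 | intermediate
19 | (E)-2-[(7R)-2,2-dimethyl-4-(3-methyl-2-oxobut-3-en-1-yl)-7-(propan-2-yl)-2,3,6,7-tetrahydro-1,2-oxasilepin-7-yl]ethenyl 4-(benzyloxy)benzoate | CC(C)[C@]1(/C=C/OC(=O)c2ccc(OCc3ccccc3)cc2)O[Si](C)(C)CC(CC(=O)C(C)=C)=CC1 | intermediate
20 | tertiary C1 radical: 19 with hydrogen added to the ring CH (C2) and the unpaired electron on the ring carbon that carries the oxobutenyl chain | CC(C)[C@]1(/C=C/OC(=O)c2ccc(OCc3ccccc3)cc2)O[Si](C)(C)C[C](CC(=O)C(C)=C)CC1 | intermediate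
21 | C6 radical: cyclopentane C1–C5 closed, O4–SiMe2–C15 bridge cis on C4 and C1, C5 carrying the CH(O-aroyl) radical on the side of the ring oxygen, C1 carrying the oxobutenyl chain | CC(C)[C@]1(O[Si](C)(C)C4)CC[C@]4(CC(=O)C(C)=C)[C@H]1[CH]OC(=O)c2ccc(OCc3ccccc3)cc2 | intermediate
22 | 9-oxodaucan-6α-yl 4-(benzyloxy)benzoate with O4 and C15 joined by SiMe2 on the β face: trans-fused bicyclo[5.3.0]decane, H5 α, C1, C4, C5 and C6 configured as in the target, C8 methyl as epimer mixture | CC(C)[C@]1(O[Si](C)(C)C4)CC[C@]24CC(=O)C(C)C[C@H](OC(=O)c3ccc(OCc5ccccc5)cc3)[C@H]21 | intermediate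
23 | potassium C8=C9 enolate of 22 | CC(C)[C@]1(O[Si](C)(C)C4)CC[C@]24CC([O-])=C(C)C[C@H](OC(=O)c3ccc(OCc5ccccc5)cc3)[C@H]21.[K+] | intermediate
24 | C8=C9 enol triflate of 22 (triflate on C9, methyl on C8) | CC(C)[C@]1(O[Si](C)(C)C4)CC[C@]24CC(OS(=O)(=O)C(F)(F)F)=C(C)C[C@H](OC(=O)c3ccc(OCc5ccccc5)cc3)[C@H]21 | intermediate
25 | dauc-8-en-6α-yl 4-(benzyloxy)benzoate with the O4–SiMe2–C15 bridge | CC(C)[C@]1(O[Si](C)(C)C4)CC[C@]24CC=C(C)C[C@H](OC(=O)c3ccc(OCc5ccccc5)cc3)[C@H]21 | intermediate
26 | 8α,9α-dihydroxydaucan-6α-yl 4-(benzyloxy)benzoate with the O4–SiMe2–C15 bridge | CC(C)[C@]1(O[Si](C)(C)C4)CC[C@]24C[C@H](O)[C@](C)(O)C[C@H](OC(=O)c3ccc(OCc5ccccc5)cc3)[C@H]21 | intermediate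
27 | (1R,4R,5S,6S,8R,9S)-4,8,9-trihydroxydaucan-6-yl 4-(benzyloxy)benzoate | CC(C)[C@]1(O)CC[C@]2(C)C[C@H](O)[C@](C)(O)C[C@H](OC(=O)c3ccc(OCc5ccccc5)cc3)[C@H]21 | intermediate
28 | (1R,4R,5S,6S,8R,9S)-4,8,9-trihydroxydaucan-6-yl 4-hydroxybenzoate | CC(C)[C@]1(O)CC[C@]2(C)C[C@H](O)[C@](C)(O)C[C@H](OC(=O)c3ccc(O)cc3)[C@H]21 | target

**Step count and risks**
Total: 16 steps. Longest linear sequence: 15 steps (steps 1 to 3 and 5 to 16, from 1 to 28); the branch 8 + 9 → 10 is one step.

Steps most likely to fail:

1. Step 11 (Proposed new method). The C6 radical may be quenched by hydrogen transfer before the 7-endo closure, hydrogen atom transfer may go to the isopropenyl ketone and not to the ring alkene, and facial control at C5 may be incomplete. Fallback with known reaction types, from 19 back to 22: K2CO3 in methanol at 0 °C should cleave the enol ester and move the ring alkene into conjugation with the ketone, giving the conjugated keto aldehyde F1. A secondary-amine-catalysed intramolecular Michael addition (pyrrolidine, benzoic acid, CHCl3) of the aldehyde α-carbon C5 to C1 should then close the cyclopentane to the bridged aldehyde F2; the tether again fixes C1, and C5 is epimerisable and can be equilibrated. SmI2 in THF/MeOH should close the seven-membered ring by ketyl–enone coupling of C6 to C7, giving the hydroxy ketone F3. Acylation of the C6 hydroxyl with 4-(benzyloxy)benzoyl chloride (Et3N, DMAP) returns to 22.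

2. Step 8. Transmetalation of the hindered alkenyl pinacol boronate to copper may be slow, so that protodeboronation or O-alkenylation of the free alcohol competes. Fallback, from 15 back to 17: KHF2 in aqueous methanol converts the boronate into the potassium alkenyltrifluoroborate F4, the established boron partner for this coupling, which is then coupled with acid 16 (CuBr, DMAP, O2, 4 Å molecular sieves, MeCN) to give 17.

3. Step 12. Deprotonation may take place at C10 under kinetic control, or the enolate may not equilibrate fully, which would give the regioisomeric triflate. Fallback, from 22 back to 24: equilibrating silylation (Me3SiCl, NaI, Et3N, MeCN) should give the tetrasubstituted trimethylsilyl enol ether F5, which is isolated and freed from any regioisomer; anhydrous CsF with PhNTf2 in dimethoxyethane then converts it into 24.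

**Further compounds**
F1 | step 11 | 2-[2,2-dimethyl-4-(3-methyl-2-oxobut-3-en-1-ylidene)-7-(propan-2-yl)-1,2-oxasilepan-7-yl]acetaldehyde, C4 configured as in 19 | CC(C)[C@]1(CC=O)O[Si](C)(C)CC(=CC(=O)C(C)=C)CC1
F2 | step 11 | bridged aldehyde: cyclopentane C1–C5 closed, O4–SiMe2–C15 bridge, C5 carrying CHO on the side of the ring oxygen, C1 carrying the 3-methyl-2-oxobut-3-en-1-yl chain | CC(C)[C@]1(O[Si](C)(C)C4)CC[C@]4(CC(=O)C(C)=C)[C@H]1C=O
F3 | step 11 | 6α-hydroxydaucan-9-one with the O4–SiMe2–C15 bridge (C8 methyl as epimer mixture) | CC(C)[C@]1(O[Si](C)(C)C4)CC[C@]24CC(=O)C(C)C[C@H](O)[C@H]21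
F4 | step 8 | potassium (E)-alkenyltrifluoroborate corresponding to 15 | CC(C)[C@](/C=C/[B-](F)(F)F)(O[Si](C)(C)CC(=C)CC(O)C(C)=C)CC=C.[K+]
F5 | step 12 | C8=C9 trimethylsilyl enol ether of 22 | CC(C)[C@]1(O[Si](C)(C)C4)CC[C@]24CC(O[Si](C)(C)C)=C(C)C[C@H](OC(=O)c3ccc(OCc5ccccc5)cc3)[C@H]21
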